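The strategy rests on one hidden feature. If the cyclopropane bond C8–C9 is cut and C11 is raised to a ketone, the cyclopentane C1-C9-C10-C11-C6 fused to ring A carries a two-carbon bridge C7–C8 between C6 and C10, the two carbons flanking the carbonyl. That bicyclo[2.2.1]heptan-7-one is the adduct of a Nazarov oxyallyl cation with an alkene.
Disconnections, backwards: the C3 carbinol (ketone reduction), C11–O (acetolysis through the nortricyclyl cation), C8–C9 (C–H insertion of a C8 carbene), then C6–C7, C8–C10 and C1–C9 in one operation (interrupted Nazarov/[3+2] of a ring-A cyclohexenyl isopropenyl ketone with phenyl vinyl sulfide), C6–C11 (carbonylative Stille) and C1=C2 (metathesis).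
Ring order: ring A first (C3, C4, C5 and C6 from (R)-pantolactone), then the cyclopentane and the second norbornane ring together, and the cyclopropane last.
C3 is carried as its 3R epimer. With O3 and O4 trans-diequatorial the ring-A half-chair is locked and steers the conrotation. The natural cis-diol would have to hold C12, O3 and a C5 methyl syn-triaxial in the product-like chair and should favour the wrong C1 epimer.
The same axial groups later force hydride onto a C3 ketone from the opposite face. This gives the natural 3S alcohol in the last step, after O4, O11 and O12 are already acetylated, so no selective acetylation is needed.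

Key step: step 16

Remark: ring A is C1 (bears C12), C2, C3, C4, C5 (CMe2), C6, and the cage arms are C6–C7–C8, C1–C9 and C6–C11–C10(Me); exo means syn to the C11 bridge; the C6 carbinol of 15 and the sulfur centre of 28 are taken as epimer mixtures and the C=N geometry of 35 and 36 is left open, because all are erased at once; Bn = benzyl, TBS = tert-butyldimethylsilyl, TBDPS = tert-butyldiphenylsilyl, TES = triethylsilyl.

Step 1
Reactants: 1 (R)-pantolactone; 2 benzyl bromide
Product: 3 (R)-O-benzylpantolactone
Conditions: Ag2O, DMF, 0 °C to rt, dark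
Reagents that add atoms: none
Why: Silver-oxide-promoted Williamson etherification runs without strong base, so the acidic C4–H next to the lactone carbonyl should not epimerise.

Step 2
Reactants: 3 (R)-O-benzylpantolactone
Product: 4 hydroxy Weinreb amide
Conditions: MeNH(OMe)·HCl, i-PrMgCl, THF, −20 to 0 °C; crude product used at once
Reagents that add atoms: N,O-dimethylhydroxylamine hydrochloride, CNOC.Cl
Why: Weinreb aminolysis with the magnesium amide opens the lactone at the acyl carbon C3 and leaves C4 untouched, and the product is carried on directly because it can relactonise.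

Step 3
Reactants: 4 hydroxy Weinreb amide
Product: 5 O6-TBS Weinreb amide
Conditions: TBSCl, imidazole, DMF, rt
Reagents that add atoms: tert-butyldimethylsilyl chloride, CC(C)(C)[Si](C)(C)Cl
Why: Imidazole-catalysed silylation of the primary neopentyl alcohol blocks relactonisation and masks C6 until step 7.

Step 4
Reactants: 5 O6-TBS Weinreb amide
Product: 6 alpha-benzyloxy aldehyde
Conditions: i-Bu2AlH, THF, −78 °C; aq. potassium sodium tartrate
Reagents that add atoms: none
Why: Hydride addition to a Weinreb amide stops at the chelated tetrahedral adduct, which releases the C3 aldehyde only on work-up and does not disturb C4.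

Step 5
Reactants: 6 alpha-benzyloxy aldehyde; 7 vinylmagnesium bromide
Product: 8 (3R,4R)-allylic alcohol
Conditions: MgBr2·OEt2 (3 equiv), CH2Cl2, −78 °C; then 7 (1 M in THF), −78 °C
Reagents that add atoms: none
Why: In this Cram-chelate Grignard addition magnesium bridges the aldehyde oxygen and the C4 benzyloxy oxygen, so the vinyl group (C2) enters C3 from the side of the C4 hydrogen, opposite the quaternary C5, and sets the 3R (syn) carbinol.

Step 6
Reactants: 8 (3R,4R)-allylic alcohol
Product: 9 O3-TBDPS O6-TBS ether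
Conditions: TBDPSCl, imidazole, DMAP (cat.), DMF, 45 °C
Reagents that add atoms: tert-butyldiphenylsilyl chloride, CC(C)(C)[Si](Cl)(c1ccccc1)c1ccccc1
Why: Standard silylation installs on O3 the silyl group most stable to acid and Lewis acid, which must outlast BF3 and every operation up to step 28.

Step 7
Reactants: 9 O3-TBDPS O6-TBS ether
Product: 10 C6 primary alcohol
Conditions: camphorsulfonic acid (10 mol %), MeOH–CH2Cl2, 0 °C
Reagents that add atoms: none
Why: Acid-catalysed methanolysis removes the primary TBS ether much faster than the secondary TBDPS ether.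

Step 8
Reactants: 10 C6 primary alcohol
Product: 11 C6 aldehyde
Conditions: Dess–Martin periodinane, CH2Cl2, rt
Reagents that add atoms: none
Why: Dess–Martin oxidation gives a non-enolisable neopentyl aldehyde under neutral conditions that spare the silyl, benzyl and vinyl groups.

Step 9
Reactants: 12 2-bromoprop-2-en-1-ol; 2 benzyl bromide
Product: 13 benzyl 2-bromoallyl ether
Conditions: NaH, THF, 0 °C; then 2, Bu4NI (cat.), rt
Reagents that add atoms: none
Why: Williamson etherification of the alkoxide with a reactive benzylic bromide supplies the C1/C12 building block.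

Step 10
Reactants: 11 C6 aldehyde; 13 benzyl 2-bromoallyl ether
Product: 15 dienol as C6 epimers, via vinyllithium 14 (not isolated)
Conditions: 13, t-BuLi (2 equiv), Et2O, −78 °C; then 11, −78 °C
Reagents that add atoms: none
Why: Bromine–lithium exchange followed by 1,2-addition of the vinyllithium to the non-enolisable aldehyde forms C1–C6, and the new C6 carbinol centre needs no control because step 11 removes it.

Step 11
Reactants: 15 dienol as C6 epimers
Product: 16 acyclic enone
Conditions: Dess–Martin periodinane, CH2Cl2, rt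
Reagents that add atoms: none
Why: Dess–Martin oxidation of the allylic alcohol merges both epimers into one C6 ketone.

Step 12
Reactants: 16 acyclic enone
Product: 17 ring-A cyclohexenone
Conditions: second-generation Grubbs catalyst (H2IMes)(PCy3)Cl2Ru=CHPh (5 mol %), toluene (0.005 M), 80 °C
Reagents that add atoms: none
Why: Ring-closing metathesis of the C3 vinyl group with the 1,1-disubstituted enone alkene closes a six-membered trisubstituted enone (C1=C2), helped by the gem-dimethyl group and touching no stereocentre.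

Step 13
Reactants: 17 ring-A cyclohexenone
Product: 19 tetrasubstituted vinyl triflate, via lithium enolate 18 (not isolated)
Conditions: LiBH(s-Bu)3, THF, −78 °C; then N-(5-chloro-2-pyridyl)bis(trifluoromethanesulfonimide), −78 to 0 °C
Reagents that add atoms: N-(5-chloro-2-pyridyl)bis(trifluoromethanesulfonimide), O=S(=O)(N(c1ccc(Cl)cn1)S(=O)(=O)C(F)(F)F)C(F)(F)F
Why: Conjugate hydride reduction of an enone with an unsubstituted beta-carbon and a hindered carbonyl gives the C6=C1 enolate regiospecifically, and O-triflation at low temperature traps it before the C12 benzyloxy group can be eliminated.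

Step 14
Reactants: 20 isopropenylmagnesium bromide; 21 tributyltin chloride
Product: 22 tributyl(isopropenyl)stannane
Conditions: THF, 0 °C to rt
Reagents that add atoms: none
Why: Transmetalation of a Grignard reagent with a chlorostannane is the standard route to vinylstannanes.

Step 15
Reactants: 19 tetrasubstituted vinyl triflate; 22 tributyl(isopropenyl)stannane
Product: 23 ring-A cyclohexenyl isopropenyl ketone
Conditions: CO (1–3 atm), Pd(PPh3)4 (5 mol %), LiCl (3 equiv), THF, 55 °C
Reagents that add atoms: carbon monoxide, [C-]#[O+]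
Why: In this carbonylative Stille coupling the triflate adds oxidatively to zerovalent palladium, CO inserts (C11), and transmetalation with reductive elimination gives the divinyl ketone, the classical entry to Nazarov substrates.

Step 16
Reactants: 23 ring-A cyclohexenyl isopropenyl ketone; 24 phenyl vinyl sulfide
Product: 27 exo-7-phenylthio tricyclic C11 ketone, via oxyallyl cation 25 (not isolated), via thionium ion 26 (not isolated)
Conditions: 24 (5 equiv), BF3·OEt2 (1.2 equiv), CH2Cl2, −78 to −20 °C; aq. NaHCO3
Reagents that add atoms: none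
Why: BF3 on the C11 oxygen turns 23 into the pentadienyl cation C9-C10-C11-C6-C1, which closes by thermal conrotatory 4π electrocyclisation (bond C1–C9, ring C1-C9-C10-C11-C6) to the oxyallyl cation 25, the CH2 of 24 then bonds to C10 (C8–C10) to give thionium ion 26, and the boron enolate carbon C6 adds to the thionium carbon (C6–C7, ring C6-C7-C8-C10-C11), a stepwise cationic [3+2] cycloaddition overall. The closest known reactions are interrupted Nazarov cyclisations of cross-conjugated dienones trapped by vinyl sulfides or allylsilanes to bicyclo[2.2.1]heptan-7-ones with two quaternary bridgeheads, and Nazarov closures onto the substituted ring carbon of 2,6,6-trimethylcyclohexenyl ketones. The first ring closes electrocyclically and the second by a formal 5-(enolendo)-exo-trig attack, which is geometrically possible because C8 stands perpendicular on C10 and holds C7 above the C6 p-orbital. C1 is set by torquoselectivity: the equatorial O3 and O4 groups hold the ring-A half-chair with C3 above and C4 below the alkene plane, and only the rotation that lifts C12 towards the face of the axial C3 hydrogen turns it into a chair with C12 axial and C9 equatorial, whereas the other sense needs a twist-boat or the diaxial conformer with O3, C12 and a C5 methyl syn-triaxial. C6 and C10 are set together because the two-carbon unit can only span one face, and the face bearing C12 should be used because bonding there leaves a C2-C1-C6-C5 torsion near 45° and puts the body of ring A exo beside the one-carbon bridge, while the other face would demand about 80° and press C2–C4 against the new bridge; the phenylthio group at C7 takes the exo position away from endo C12 and this centre is erased in step 17. The step needs capture to outrun proton loss from C9 or the C10 methyl and 1,2-shifts from C1 or C5, which the excess of nucleophilic alkene at low temperature serves, and it needs the CH2 to choose C10, which the flanking of C6 by the quaternary C1 and C5 secures.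

Step 17
Reactants: 27 exo-7-phenylthio tricyclic C11 ketone
Product: 29 C7=C8 norbornenone, via sulfoxide 28 (not isolated)
Conditions: mCPBA (1.0 equiv), toluene, −40 °C; then solid NaHCO3, 110 °C
Reagents that add atoms: none
Why: Chemoselective sulfur oxidation is followed by thermal syn (Ei) sulfoxide elimination, which can only give the C7=C8 alkene because C6 has no hydrogen and the exo sulfoxide is coplanar with the exo C8–H.

Step 18
Reactants: 29 C7=C8 norbornenone
Product: 30 C11 alcohol with OH on the ring-A side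
Conditions: LiAlH4, Et2O, −78 to 0 °C
Reagents that add atoms: none
Why: Hydride addition to the 7-norbornenone carbonyl should come from the open side over the C7=C8 double bond, because the other side is covered by ring A (exo C2 and the axial hydrogens at C2 and C4), which sets C11 with the hydroxyl anti to the alkene.

Step 19
Reactants: 30 C11 alcohol with OH on the ring-A side
Product: 31 C11 TES ether
Conditions: TESOTf, 2,6-lutidine, CH2Cl2, 0 °C
Reagents that add atoms: triethylsilyl trifluoromethanesulfonate, CC[Si](CC)(CC)OS(=O)(=O)C(F)(F)F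
Why: Silyl triflate silylation reaches even this crowded secondary alcohol and gives a group that fluoride removes later in the presence of TBDPS.

Step 20
Reactants: 31 C11 TES ether
Product: 33 exo-C8 alcohol, via organoborane 32 (not isolated)
Conditions: 9-BBN (3 equiv), THF, 60 °C; then H2O2 (30 %), NaOH (3 M), 0 °C to rt
Reagents that add atoms: hydrogen peroxide, OO
Why: Brown hydroboration–oxidation adds syn on the exo face (the endo face is closed by C12, and only the C11 hydrogen lies over the exo face), and boron should go to C8 because C7 adjoins C6 with both C5 methyl groups astride it while C8 adjoins only the methyl-bearing C10; the exo C8 carbinol centre is erased in step 21.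

Step 21
Reactants: 33 exo-C8 alcohol
Product: 34 C8 ketone
Conditions: Dess–Martin periodinane, CH2Cl2, rt
Reagents that add atoms: none
Why: Dess–Martin oxidation gives the camphor-type ketone without affecting the silyl and benzyl ethers.

Step 22
Reactants: 34 C8 ketone
Product: 35 C8 tosylhydrazone
Conditions: TsNHNH2, pyridinium p-toluenesulfonate (cat.), EtOH, 70 °C
Reagents that add atoms: p-toluenesulfonyl hydrazide, Cc1ccc(cc1)S(=O)(=O)NN
Why: Hydrazone condensation works on ketones flanked by one quaternary bridgehead and one CH2, as it does for camphor.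

Step 23
Reactants: 35 C8 tosylhydrazone
Product: 38 nortricyclene TES ether, via sodium salt 36 (not isolated), via diazoalkane 37 (not isolated)
Conditions: NaH (1.1 equiv), diglyme, rt; then 140 °C
Reagents that add atoms: none
Why: In this aprotic Bamford–Stevens reaction the salt loses sulfinate, the diazoalkane loses N2, and the C8 carbene inserts into the nearby endo C9–H (bond C8–C9) as camphor tosylhydrazone does on the way to tricyclene, the rigid cage fixing the configurations of C8 and C9.

Step 24
Reactants: 38 nortricyclene TES ether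
Product: 39 C11 nortricyclanol
Conditions: HF·pyridine, pyridine, THF, 0 °C
Reagents that add atoms: none
Why: Buffered fluoride cleaves the TES ether much faster than the TBDPS ether and is too weakly acidic to ionise the cyclopropylcarbinyl C–O bond.

Step 25
Reactants: 39 C11 nortricyclanol
Product: 41 C11 acetate with OAc on the C7 side, via mesylate 40 (not isolated)
Conditions: MsCl, Et3N, CH2Cl2, −20 °C; then NaOAc in AcOH, CH2Cl2 removed, 40 °C
Reagents that add atoms: sodium acetate, CC(=O)[O-].[Na+]
Why: Mesylation through sulfene is followed by buffered acetolysis, an SN1 reaction through the bisected cyclopropylcarbinyl (3-nortricyclyl) cation, in which acetate should enter C11 from the open C7 side, opposite both ring A and the departing mesylate, giving net inversion to the natural configuration.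

Step 26
Reactants: 41 C11 acetate with OAc on the C7 side
Product: 42 C4,C12-diol
Conditions: H2 (1 atm), 10 % Pd on carbon, EtOAc–EtOH, rt
Reagents that add atoms: none
Why: Catalytic hydrogenolysis removes both benzyl ethers under neutral conditions that leave the nortricyclene cyclopropane, the acetate and the TBDPS ether intact.

Step 27
Reactants: 42 C4,C12-diol
Product: 43 triacetate O3-TBDPS ether
Conditions: Ac2O, DMAP (cat.), pyridine, rt
Reagents that add atoms: acetic anhydride, CC(=O)OC(C)=O
Why: DMAP-catalysed acetylation esterifies the primary C12 and the equatorial C4 hydroxyl groups exhaustively while O3 is still protected, so no selectivity is asked of it.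

Step 28
Reactants: 43 triacetate O3-TBDPS ether
Product: 44 3-epi alcohol
Conditions: Bu4NF, AcOH (1:1), THF, rt to 40 °C
Reagents that add atoms: none
Why: Fluoride desilylation buffered with acetic acid frees the equatorial C3 hydroxyl without the basic alkoxide that would trigger acetyl migration from O4.

Step 29
Reactants: 44 3-epi alcohol
Product: 45 C3 ketone triacetate
Conditions: Dess–Martin periodinane, CH2Cl2, rt
Reagents that add atoms: none
Why: Neutral Dess–Martin oxidation gives the alpha-acetoxy ketone without enolising C4.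

Step 30
Reactants: 45 C3 ketone triacetate
Product: 46 CNP0111873.1
Conditions: NaBH4, MeOH–CH2Cl2, −40 °C; AcOH quench
Reagents that add atoms: none
Why: In this steric-approach-controlled hydride reduction the axial trajectory to C3 is closed by the syn-axial C12 and C5 methyl groups (as the angular methyls close the beta face of 11-oxo steroids), so hydride comes from the opposite face and sets the axial 3S alcohol cis to O4, and borohydride at low temperature spares the acetates.

Compound list
1 | (R)-pantolactone | CC1(C)COC(=O)[C@@H]1O | starting material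
2 | benzyl bromide | BrCc1ccccc1 | starting material
3 | (R)-O-benzylpantolactone, (3R)-3-benzyloxy-4,4-dimethyloxolan-2-one | CC1(C)COC(=O)[C@@H]1OCc1ccccc1 | intermediate
4 | (2R)-2-benzyloxy-4-hydroxy-N-methoxy-N,3,3-trimethylbutanamide | CON(C)C(=O)[C@H](OCc1ccccc1)C(C)(C)CO | intermediate
5 | (2R)-2-benzyloxy-4-(TBS-oxy)-N-methoxy-N,3,3-trimethylbutanamide | CON(C)C(=O)[C@H](OCc1ccccc1)C(C)(C)CO[Si](C)(C)C(C)(C)C | intermediate
6 | (2R)-2-benzyloxy-4-(TBS-oxy)-3,3-dimethylbutanal | O=C[C@H](OCc1ccccc1)C(C)(C)CO[Si](C)(C)C(C)(C)C | intermediate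
7 | vinylmagnesium bromide | C=C[Mg]Br | starting material
8 | (3R,4R)-4-benzyloxy-6-(TBS-oxy)-5,5-dimethylhex-1-en-3-ol | C=C[C@@H](O)[C@H](OCc1ccccc1)C(C)(C)CO[Si](C)(C)C(C)(C)C | intermediate
9 | (3R,4R)-4-benzyloxy-3-(TBDPS-oxy)-6-(TBS-oxy)-5,5-dimethylhex-1-ene | C=C[C@@H](O[Si](c1ccccc1)(c1ccccc1)C(C)(C)C)[C@H](OCc1ccccc1)C(C)(C)CO[Si](C)(C)C(C)(C)C | intermediate
10 | (3R,4R)-3-benzyloxy-4-(TBDPS-oxy)-2,2-dimethylhex-5-en-1-ol | C=C[C@@H](O[Si](c1ccccc1)(c1ccccc1)C(C)(C)C)[C@H](OCc1ccccc1)C(C)(C)CO | intermediate
11 | (3R,4R)-3-benzyloxy-4-(TBDPS-oxy)-2,2-dimethylhex-5-enal | C=C[C@@H](O[Si](c1ccccc1)(c1ccccc1)C(C)(C)C)[C@H](OCc1ccccc1)C(C)(C)C=O | intermediate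
12 | 2-bromoprop-2-en-1-ol | C=C(Br)CO | starting material
13 | benzyl 2-bromoallyl ether | C=C(Br)COCc1ccccc1 | intermediate
14 | 3-benzyloxyprop-1-en-2-yllithium | [Li]C(=C)COCc1ccccc1 | intermediate
15 | (5R,6R)-5-benzyloxy-2-(benzyloxymethyl)-6-(TBDPS-oxy)-4,4-dimethylocta-1,7-dien-3-ol, both carbinol (C6) epimers | C=C[C@@H](O[Si](c1ccccc1)(c1ccccc1)C(C)(C)C)[C@H](OCc1ccccc1)C(C)(C)C(O)C(=C)COCc1ccccc1 | intermediate
16 | (5R,6R)-5-benzyloxy-2-(benzyloxymethyl)-6-(TBDPS-oxy)-4,4-dimethylocta-1,7-dien-3-one | C=C[C@@H](O[Si](c1ccccc1)(c1ccccc1)C(C)(C)C)[C@H](OCc1ccccc1)C(C)(C)C(=O)C(=C)COCc1ccccc1 | intermediate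
17 | (4R,5R)-5-benzyloxy-2-(benzyloxymethyl)-4-(TBDPS-oxy)-6,6-dimethylcyclohex-2-en-1-one | O=C1C(COCc2ccccc2)=C[C@@H](O[Si](c2ccccc2)(c2ccccc2)C(C)(C)C)[C@H](OCc2ccccc2)C1(C)C | intermediate
18 | lithium C6=C1 enolate of the 2,3-dihydro derivative of 17 | [Li]OC1=C(COCc2ccccc2)C[C@@H](O[Si](c2ccccc2)(c2ccccc2)C(C)(C)C)[C@H](OCc2ccccc2)C1(C)C | intermediate
19 | (4R,5R)-5-benzyloxy-2-(benzyloxymethyl)-4-(TBDPS-oxy)-6,6-dimethylcyclohex-1-en-1-yl triflate | O=S(=O)(OC1=C(COCc2ccccc2)C[C@@H](O[Si](c2ccccc2)(c2ccccc2)C(C)(C)C)[C@H](OCc2ccccc2)C1(C)C)C(F)(F)F | intermediate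
20 | isopropenylmagnesium bromide | CC(=C)[Mg]Br | starting material
21 | tributyltin chloride | CCCC[Sn](Cl)(CCCC)CCCC | starting material
22 | tributyl(isopropenyl)stannane | CC(=C)[Sn](CCCC)(CCCC)CCCC | intermediate
23 | 1-[(4R,5R)-5-benzyloxy-2-(benzyloxymethyl)-4-(TBDPS-oxy)-6,6-dimethylcyclohex-1-en-1-yl]-2-methylprop-2-en-1-one (O3 and O4 trans) | C=C(C)C(=O)C1=C(COCc2ccccc2)C[C@@H](O[Si](c2ccccc2)(c2ccccc2)C(C)(C)C)[C@H](OCc2ccccc2)C1(C)C | intermediate
24 | phenyl vinyl sulfide | C=CSc1ccccc1 | starting material
25 | BF3-bound oxyallyl cation (C10-C11-C6) of the hydrindane, C1 quaternary with C12 on the face of O4 | C[C+]1C[C@@]2(COCc3ccccc3)C[C@@H](O[Si](c3ccccc3)(c3ccccc3)C(C)(C)C)[C@H](OCc3ccccc3)C(C)(C)C2=C1O[B-](F)(F)F | intermediate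
26 | thionium ion, C10 alkylated by C8 on the C12 face, boron enolate C6=C11 | C[C@@]1(CC=[S+]c3ccccc3)C[C@@]2(COCc3ccccc3)C[C@@H](O[Si](c3ccccc3)(c3ccccc3)C(C)(C)C)[C@H](OCc3ccccc3)C(C)(C)C2=C1O[B-](F)(F)F | intermediate
27 | tricyclic C11 ketone: ring A fused at C1–C6 to a bicyclo[2.2.1]heptan-7-one (bridgeheads C6 and C10), C2 exo and C12 endo at C1, exo-PhS at C7, 3-O-TBDPS, 4-O-Bn, 12-O-Bn | c1ccccc1COC[C@]12C[C@@H](O[Si](c4ccccc4)(c4ccccc4)C(C)(C)C)[C@H](OCc4ccccc4)C(C)(C)[C@]13[C@@H](Sc4ccccc4)C[C@](C)(C2)C3=O | intermediate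
28 | C7 exo-phenylsulfoxide of 27 (both sulfur epimers) | c1ccccc1COC[C@]12C[C@@H](O[Si](c4ccccc4)(c4ccccc4)C(C)(C)C)[C@H](OCc4ccccc4)C(C)(C)[C@]13[C@@H](S(=O)c4ccccc4)C[C@](C)(C2)C3=O | intermediate
29 | C7=C8 norbornenone (C11 ketone) | c1ccccc1COC[C@]12C[C@@H](O[Si](c4ccccc4)(c4ccccc4)C(C)(C)C)[C@H](OCc4ccccc4)C(C)(C)[C@]13C=C[C@](C)(C2)C3=O | intermediate
30 | C11 alcohol, OH anti to C7=C8 (on the ring-A side) | c1ccccc1COC[C@]12C[C@@H](O[Si](c4ccccc4)(c4ccccc4)C(C)(C)C)[C@H](OCc4ccccc4)C(C)(C)[C@]13C=C[C@](C)(C2)[C@@H]3O | intermediate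
31 | C11 TES ether of 30 | c1ccccc1COC[C@]12C[C@@H](O[Si](c4ccccc4)(c4ccccc4)C(C)(C)C)[C@H](OCc4ccccc4)C(C)(C)[C@]13C=C[C@](C)(C2)[C@@H]3O[Si](CC)(CC)CC | intermediate
32 | exo-C8 B-alkyl-9-borabicyclo[3.3.1]nonane | c1ccccc1COC[C@]12C[C@@H](O[Si](c4ccccc4)(c4ccccc4)C(C)(C)C)[C@H](OCc4ccccc4)C(C)(C)[C@]13C[C@@H](B4C5CCCC4CCC5)[C@](C)(C2)[C@@H]3O[Si](CC)(CC)CC | intermediate
33 | exo-C8 alcohol | c1ccccc1COC[C@]12C[C@@H](O[Si](c4ccccc4)(c4ccccc4)C(C)(C)C)[C@H](OCc4ccccc4)C(C)(C)[C@]13C[C@@H](O)[C@](C)(C2)[C@@H]3O[Si](CC)(CC)CC | intermediate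
34 | C8 ketone | c1ccccc1COC[C@]12C[C@@H](O[Si](c4ccccc4)(c4ccccc4)C(C)(C)C)[C@H](OCc4ccccc4)C(C)(C)[C@]13CC(=O)[C@](C)(C2)[C@@H]3O[Si](CC)(CC)CC | intermediate
35 | C8 tosylhydrazone | c1ccccc1COC[C@]12C[C@@H](O[Si](c4ccccc4)(c4ccccc4)C(C)(C)C)[C@H](OCc4ccccc4)C(C)(C)[C@]13CC(=NNS(=O)(=O)c4ccc(C)cc4)[C@](C)(C2)[C@@H]3O[Si](CC)(CC)CC | intermediate
36 | sodium salt of 35 | [Na+].c1ccccc1COC[C@]12C[C@@H](O[Si](c4ccccc4)(c4ccccc4)C(C)(C)C)[C@H](OCc4ccccc4)C(C)(C)[C@]13CC(=N[N-]S(=O)(=O)c4ccc(C)cc4)[C@](C)(C2)[C@@H]3O[Si](CC)(CC)CC | intermediate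
37 | C8 diazoalkane | c1ccccc1COC[C@]12C[C@@H](O[Si](c4ccccc4)(c4ccccc4)C(C)(C)C)[C@H](OCc4ccccc4)C(C)(C)[C@]13CC(=[N+]=[N-])[C@](C)(C2)[C@@H]3O[Si](CC)(CC)CC | intermediate
38 | nortricyclene (cyclopropane C8-C9-C10), 11-O-TES on the ring-A side, 3-O-TBDPS, 4-O-Bn, 12-O-Bn | c1ccccc1COC[C@]12C[C@@H](O[Si](c4ccccc4)(c4ccccc4)C(C)(C)C)[C@H](OCc4ccccc4)C(C)(C)[C@]13C[C@@H]1[C@H]2[C@]1(C)[C@@H]3O[Si](CC)(CC)CC | intermediate
39 | C11 nortricyclanol, OH on the ring-A side | c1ccccc1COC[C@]12C[C@@H](O[Si](c4ccccc4)(c4ccccc4)C(C)(C)C)[C@H](OCc4ccccc4)C(C)(C)[C@]13C[C@@H]1[C@H]2[C@]1(C)[C@@H]3O | intermediate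
40 | C11 mesylate of 39 | c1ccccc1COC[C@]12C[C@@H](O[Si](c4ccccc4)(c4ccccc4)C(C)(C)C)[C@H](OCc4ccccc4)C(C)(C)[C@]13C[C@@H]1[C@H]2[C@]1(C)[C@@H]3OS(C)(=O)=O | intermediate
41 | C11 acetate, OAc on the C7 side (natural C11 configuration) | c1ccccc1COC[C@]12C[C@@H](O[Si](c4ccccc4)(c4ccccc4)C(C)(C)C)[C@H](OCc4ccccc4)C(C)(C)[C@]13C[C@@H]1[C@H]2[C@]1(C)[C@H]3OC(C)=O | intermediate
42 | C4,C12-diol, 11-OAc, 3-O-TBDPS | OC[C@]12C[C@@H](O[Si](c4ccccc4)(c4ccccc4)C(C)(C)C)[C@H](O)C(C)(C)[C@]13C[C@@H]1[C@H]2[C@]1(C)[C@H]3OC(C)=O | intermediate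
43 | 4,11,12-triacetate, 3-O-TBDPS | CC(=O)OC[C@]12C[C@@H](O[Si](c4ccccc4)(c4ccccc4)C(C)(C)C)[C@H](OC(C)=O)C(C)(C)[C@]13C[C@@H]1[C@H]2[C@]1(C)[C@H]3OC(C)=O | intermediate
44 | 3-epi-target, equatorial 3R alcohol trans to O4 | CC(=O)OC[C@]12C[C@@H](O)[C@H](OC(C)=O)C(C)(C)[C@]13C[C@@H]1[C@H]2[C@]1(C)[C@H]3OC(C)=O | intermediate
45 | C3 ketone 4,11,12-triacetate | CC(=O)OC[C@]12CC(=O)[C@H](OC(C)=O)C(C)(C)[C@]13C[C@@H]1[C@H]2[C@]1(C)[C@H]3OC(C)=O | intermediate
46 | CNP0111873.1 | CC(=O)OC[C@]12C[C@H](O)[C@H](OC(C)=O)C(C)(C)[C@]13C[C@@H]1[C@H]2[C@]1(C)[C@H]3OC(C)=O | target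

Total step count: 30. Longest linear sequence: 28 steps (1–8, 10–13, 15–30); steps 9 and 14 prepare side reagents.

Steps most likely to fail

Step 16. The oxyallyl cation may be quenched by proton loss or by a Wagner–Meerwein shift before the alkene arrives. The enolate may fail to close on the thionium ion at C6, which lies between two quaternary carbons. The alkene may also add with poor facial selectivity. The fallback sets out from 23 and comes back at 39. Dienone 23 is cyclised without a trap (BF3·OEt2 or MeSO3H, CH2Cl2) in an ordinary Nazarov reaction that ends by proton loss from C9 and gives the cis-fused hydrindenone F1. Its only acidic position, C6–H, is deprotonated with LiN(i-Pr)2, and the cross-conjugated dienolate is treated with vinyltriphenylphosphonium bromide. Michael addition of C6 to the vinyl CH2 (C6–C7), addition of the ylide carbon C8 to the enone carbon C9 (C8–C9) and displacement of triphenylphosphine by the enolate carbon C10 (C8–C10) give the C11 nortricyclanone F2 in one operation, a known bicycloannulation of enone alpha'-enolates. LiAlH4 reduction from the open C7 side then gives 39.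

Step 25. After ionisation, acetate may be captured at C8 or C9 rather than at the crowded C11 (opening to a homoallylic norbornenyl acetate), or capture at C11 may show poor facial selectivity. The fallback sets out from 39 and comes back at 41, and it replaces ionisation by thermodynamic control. Alcohol 39 is equilibrated with Al(Oi-Pr)3 and a trace of acetone in refluxing toluene–i-PrOH. This is a Meerwein–Ponndorf–Verley/Oppenauer equilibration running through the ketone F2, and it drains the strained epimer under ring A into the less hindered C11-epimeric alcohol F3 with the hydroxyl on the C7 side. Acetylation (Ac2O, DMAP, pyridine) then gives 41.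

Step 20. Boron may also add to C7 (poor regioselectivity between two neopentyl-type alkene carbons), or the hindered alkene may react sluggishly. The fallback sets out from 27 and comes back at 34, and it keeps the sulfur as a regiochemical marker. N-Chlorosuccinimide followed by Et3N dehydrogenates the sulfide through its thionium ion to the C7 vinyl sulfide ketone F4. LiAlH4 reduces C11 from the alkene side to the vinyl sulfide alcohol F5, and TESOTf with 2,6-lutidine gives its TES ether F6. Hydroboration with BH3·THF must now place boron on C8, the less substituted and more nucleophilic carbon of the trisubstituted vinyl sulfide, and oxidation with Me3NO gives the exo-C8 alcohol with an endo C7 phenylthio group F7. Dess–Martin oxidation gives the alpha-phenylthio C8 ketone F8, and SmI2 in THF–MeOH removes the alpha-sulfur substituent to give 34.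

Further compounds
F1 | step 16 | cis-fused hydrindenone from the untrapped Nazarov reaction (C9=C10 enone, C6–H on the C12 face) | CC1=C[C@@]2(COCc3ccccc3)C[C@@H](O[Si](c3ccccc3)(c3ccccc3)C(C)(C)C)[C@H](OCc3ccccc3)C(C)(C)[C@H]2C1=O
F2 | step 16 | C11 nortricyclanone | c1ccccc1COC[C@]12C[C@@H](O[Si](c4ccccc4)(c4ccccc4)C(C)(C)C)[C@H](OCc4ccccc4)C(C)(C)[C@]13C[C@@H]1[C@H]2[C@]1(C)C3=O
F3 | step 25 | C11-epimeric nortricyclanol, OH on the C7 side | c1ccccc1COC[C@]12C[C@@H](O[Si](c4ccccc4)(c4ccccc4)C(C)(C)C)[C@H](OCc4ccccc4)C(C)(C)[C@]13C[C@@H]1[C@H]2[C@]1(C)[C@H]3O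
F4 | step 20 | C7 vinyl sulfide C11 ketone | c1ccccc1COC[C@]12C[C@@H](O[Si](c4ccccc4)(c4ccccc4)C(C)(C)C)[C@H](OCc4ccccc4)C(C)(C)[C@]13C(Sc4ccccc4)=C[C@](C)(C2)C3=O
F5 | step 20 | C7 vinyl sulfide C11 alcohol, OH on the ring-A side | c1ccccc1COC[C@]12C[C@@H](O[Si](c4ccccc4)(c4ccccc4)C(C)(C)C)[C@H](OCc4ccccc4)C(C)(C)[C@]13C(Sc4ccccc4)=C[C@](C)(C2)[C@@H]3O
F6 | step 20 | TES ether of F5 | c1ccccc1COC[C@]12C[C@@H](O[Si](c4ccccc4)(c4ccccc4)C(C)(C)C)[C@H](OCc4ccccc4)C(C)(C)[C@]13C(Sc4ccccc4)=C[C@](C)(C2)[C@@H]3O[Si](CC)(CC)CC
F7 | step 20 | exo-C8 alcohol with endo C7 phenylthio group | c1ccccc1COC[C@]12C[C@@H](O[Si](c4ccccc4)(c4ccccc4)C(C)(C)C)[C@H](OCc4ccccc4)C(C)(C)[C@]13[C@H](Sc4ccccc4)[C@@H](O)[C@](C)(C2)[C@@H]3O[Si](CC)(CC)CC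
F8 | step 20 | alpha-phenylthio C8 ketone | c1ccccc1COC[C@]12C[C@@H](O[Si](c4ccccc4)(c4ccccc4)C(C)(C)C)[C@H](OCc4ccccc4)C(C)(C)[C@]13[C@H](Sc4ccccc4)C(=O)[C@](C)(C2)[C@@H]3O[Si](CC)(CC)CC
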